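The earlier runs and the new flask stem from a simulated flask on assumed constants, noise included.

**Two constants.** The constants we can read from the alpha and epsilon runs are a time and a count, and they form a ladder.

| flask | D | Q | remark | time |
|---|---|---|---|---|
| alpha | 0.95 M | 0.315 M | run made earlier |  |
| epsilon | 1.3 M | 0.315 M | run made earlier |  |
| south-east | 0.63 M | 0.315 M |  | 3.0 h |
| north-west | 0.63 M | 0.945 M |  | 3.0 h |
| south-west | 0.63 M | 0.630 M |  | 3.0 h |

| run | time / min | Z / % | D / % |
|---|---|---|---|
| alpha | 3.00 | 14.8 | 68.3 |
| alpha | 6.00 | 11.1 | 64.3 |
| alpha | 15.0 | 7.6 | 56.6 |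
| alpha | 40.0 | 1.9 | 53.6 |
| epsilon | 3.00 | 10.3 | 72.9 |
| epsilon | 6.00 | 8.4 | 69.7 |
| epsilon | 15.0 | 2.5 | 64.7 |
| epsilon | 40.0 | 0.2 | 65.0 |

(scatter of a reading: 1 percentage point)

- the numbers in the tables scatter by 1 percentage point (one standard deviation)

1. which of these holds the largest part of the D at the end of south-east (Z / D / E / L)
2. which of these holds the largest part of the D at the end of north-west (Z / D / E / L)
3. which of these holds the largest part of the D at the end of south-west (Z / D / E / L)
4. amount of Z at the end of south-west, in percent of the D charged

**Fast rung.** By 3.00 min, alpha has lost 0.301 M of D and epsilon 0.352 M, close to the 0.315 M of Q charged in each. That is about one D per Q within minutes.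

**Slower rung.** Z then fades, with a half-time of about 12.5 min read from alpha, while D keeps dropping. By 40.0 min the D lost stands at 0.441 M in alpha and 0.455 M in epsilon. Dividing each by the Q charged and averaging gives 1.42, our turnover count: D lost for good per Q charged. It is a reading, and it carries their scatter.

**Last rung.** The 3.0 h of the new flasks is far longer than that half-time, so we reckon them as finished. In south-east the count asks for 0.448 M of D, less than the 0.63 M charged. Q is therefore the limiting reagent, and 28.9% of the D should remain. The count does not say how the spent D divides among the products, so putting D first there is our judgement, not a result of the count. In south-west and north-west the count asks for 0.896 M and 1.34 M, more than the D charged, so D should fall close to nothing. In those two flasks, too, the count does not say how the products divide.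

**The forecast.** It named L, which differs from our choice, for south-east, E for north-west and E for south-west, with 33% of Z in south-west (range 25% to 40%), holding that “Q + D outruns Z + D”.

**The result.**

    D + Q → Z + G (k = 0.0150 L mol⁻¹ s⁻¹)
    D + Q → L + G (k = 0.00860 L mol⁻¹ s⁻¹)
    Q + Z → E + G (k = 0.00350 L mol⁻¹ s⁻¹)
    Q + L → E + G (k = 0.0300 L mol⁻¹ s⁻¹)
    D + Z → J (k = 0.00190 L mol⁻¹ s⁻¹)

South-east ends with D first of the four at 30.1%, above L at 10.8%, against our 28.9%. Its J, which holds two D, stands at 52.5%. North-west ends on E and south-west on E, with D at 0.0186% and 1.01% and Z in south-west at 19.3%. The neighbour flask is south-west with 0.25 M of Q. The count asks for 0.355 M of D, leaving 43.7%. That flask ends with 42% of its D unbound.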